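**Plan**

Flavanone numbering is used (O1, C2, C3, C4, C4a, C5 to C8, C8a; primes for ring B); TBS = tert-butyldimethylsilyl.
- The retrosynthesis first removes three TBS ethers, then cuts C2–C3 of ring C. C2 carries one hydrogen, O1 and the electron-rich ring B, so with ring C opened it is the OCH2 of an aryl benzyl ether lying 1,6 to C3, the carbene carbon of a diazomethyl ketone.
- Further cuts: the diazo group (back to a methyl ketone), the O1–C2 ether bond (ring A phenol plus ring B benzylic alcohol), the C8–prenyl bond, and the C1'–C2 bond (a formyl group on the chromene).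
- Forward: ring A ketone in two steps, ring B alcohol in four, Mitsunobu union, diazo transfer, ring C closed last by C–H insertion, then desilylation.
- C2 is the only stereocentre. It is set as (S) in the insertion by the chiral dirhodium carboxylate and kept by a non-basic deprotection.

Key step: step 9

Assumption: the enantiomer of Rh2(PTTL)4 that replaces the benzylic hydrogen leading to (2S) is used in step 9.
Assumption: 7-hydroxy-2,2-dimethylchroman-4-one (5) is taken as purchasable.

**Route**

Step 1
Reactants: 1 2,4,6-trihydroxyacetophenone; 2 1-bromo-3-methylbut-2-ene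
Product: 3 1-[2,4,6-trihydroxy-3-(3-methylbut-2-en-1-yl)phenyl]ethanone
Conditions: DBU, THF, 0 °C to rt
Reagents that add atoms: 1-bromo-3-methylbut-2-ene (compound 2), CC(C)=CCBr
Why: C-alkylation of an acylphloroglucinol anion, whose soft ring carbons are the nucleophilic sites; the two free ring positions of 1 are equivalent, so mono-C-prenylation can give only one regioisomer.

Step 2
Reactants: 3 1-[2,4,6-trihydroxy-3-(3-methylbut-2-en-1-yl)phenyl]ethanone
Product: 4 1-[4,6-bis(TBSO)-2-hydroxy-3-(3-methylbut-2-en-1-yl)phenyl]ethanone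
Conditions: TBSCl (2.1 equiv), imidazole, CH2Cl2/DMF, 0 °C
Reagents that add atoms: tert-butyldimethylsilyl chloride, CC(C)(C)[Si](C)(C)Cl
Why: Phenol silylation, expected to take the acidic para hydroxyl first and then the ortho hydroxyl next to the ring hydrogen, leaving the hydroxyl wedged between acetyl and prenyl free as the hydrogen-bonded, most hindered one.

Step 3
Reactants: 5 7-hydroxy-2,2-dimethylchroman-4-one
Product: 7 2,2-dimethyl-2H-chromen-7-ol, via 2,2-dimethylchromane-4,7-diol 6 (not isolated)
Conditions: NaBH4, MeOH, 0 °C to rt; aq. HCl quench; crude diol, p-TsOH·H2O (cat.), toluene, 80 °C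
Reagents that add atoms: none
Why: Borohydride reduction of the aryl ketone followed by acid-catalysed E1 dehydration of the benzylic alcohol, whose cation is stabilised by the para hydroxyl and can lose a proton only towards the chromene double bond.

Step 4
Reactants: 7 2,2-dimethyl-2H-chromen-7-ol
Product: 8 7-hydroxy-2,2-dimethyl-2H-chromene-6-carbaldehyde
Conditions: MgCl2, Et3N, paraformaldehyde, MeCN, reflux
Reagents that add atoms: paraformaldehyde (as formaldehyde), C=O
Why: Magnesium-mediated ortho-formylation of a phenol, in which the magnesium phenoxide delivers formaldehyde to an ortho carbon and a second formaldehyde oxidises the hydroxymethyl intermediate by hydride transfer; of the two ortho carbons the open one para to the ring oxygen should react, not the one flanked by two oxygens.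

Step 5
Reactants: 8 7-hydroxy-2,2-dimethyl-2H-chromene-6-carbaldehyde
Product: 9 7-(TBSO)-2,2-dimethyl-2H-chromene-6-carbaldehyde
Conditions: TBSCl, imidazole, DMF, rt
Reagents that add atoms: tert-butyldimethylsilyl chloride, CC(C)(C)[Si](C)(C)Cl
Why: Standard silyl ether formation on the only hydroxyl, which caps the phenol with a group that offers the later carbene no activated C–H bond.

Step 6
Reactants: 9 7-(TBSO)-2,2-dimethyl-2H-chromene-6-carbaldehyde
Product: 10 [7-(TBSO)-2,2-dimethyl-2H-chromen-6-yl]methanol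
Conditions: NaBH4, EtOH/THF, 0 °C; water quench
Reagents that add atoms: none
Why: Chemoselective hydride reduction of the aldehyde, run cold and briefly so that the silyl group does not migrate from the phenol oxygen to the new alkoxide, with the chromene alkene inert to borohydride.

Step 7
Reactants: 4 1-[4,6-bis(TBSO)-2-hydroxy-3-(3-methylbut-2-en-1-yl)phenyl]ethanone; 10 [7-(TBSO)-2,2-dimethyl-2H-chromen-6-yl]methanol
Product: 11 1-{2-{[7-(TBSO)-2,2-dimethyl-2H-chromen-6-yl]methoxy}-4,6-bis(TBSO)-3-(3-methylbut-2-en-1-yl)phenyl}ethanone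
Conditions: PPh3, DIAD, THF, 0 °C to rt
Reagents that add atoms: none
Why: Mitsunobu etherification, in which the acidic chelated phenol protonates the betaine and then displaces the primary benzylic oxyphosphonium group under neutral conditions that leave the three aryl silyl ethers intact.

Step 8
Reactants: 11 1-{2-{[7-(TBSO)-2,2-dimethyl-2H-chromen-6-yl]methoxy}-4,6-bis(TBSO)-3-(3-methylbut-2-en-1-yl)phenyl}ethanone
Product: 13 1-{2-{[7-(TBSO)-2,2-dimethyl-2H-chromen-6-yl]methoxy}-4,6-bis(TBSO)-3-(3-methylbut-2-en-1-yl)phenyl}-2-diazoethanone, via alpha-trifluoroacetyl ketone 12 (not isolated)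
Conditions: LiN(SiMe3)2, THF, −78 °C; CF3CO2CH2CF3, −78 °C; cold 1 M HCl work-up; then MsN3, Et3N, H2O (1 equiv), MeCN, rt
Reagents that add atoms: methanesulfonyl azide, CS(=O)(=O)N=[N+]=[N-] (supplies the two diazo nitrogens); 2,2,2-trifluoroethyl trifluoroacetate, O=C(OCC(F)(F)F)C(F)(F)F (supplies the trifluoroacetyl group of 12 only, lost again on the way to 13)
Why: Detrifluoroacetylative diazo transfer of the Regitz type, in which the kinetic lithium enolate of the only enolisable position (the methyl group) is trifluoroacetylated and the resulting 1,3-diketone accepts the diazo group from the sulfonyl azide while the trifluoroacetyl group leaves as the N-sulfonyl amide.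

Step 9
Reactants: 13 1-{2-{[7-(TBSO)-2,2-dimethyl-2H-chromen-6-yl]methoxy}-4,6-bis(TBSO)-3-(3-methylbut-2-en-1-yl)phenyl}-2-diazoethanone
Product: 14 (2S)-5,7-bis(TBSO)-2-[7-(TBSO)-2,2-dimethyl-2H-chromen-6-yl]-8-(3-methylbut-2-en-1-yl)chroman-4-one
Conditions: Rh2(PTTL)4 (dirhodium tetrakis[N-phthaloyl-tert-leucinate], 2 mol%, enantiomer giving 2S), CH2Cl2, 0 °C, slow addition of 13
Reagents that add atoms: none
Why: The catalyst expels nitrogen from 13 to give an electrophilic carbenoid of divalent rhodium, whose carbene carbon (future C3) takes one hydrogen of the ArO–CH2–Ar' methylene in a concerted, hydride-like three-centre transfer while bonding to that carbon. The closest known reaction type is the enantioselective intramolecular C–H insertion of 2-alkoxyaryl diazomethyl ketones under chiral dirhodium tetracarboxylates, which gives 2-substituted chroman-4-ones. Ring C closes as a six-membered ring by 1,6-insertion, forming the C2–C3 bond between the carbene carbon and the ether methylene. C2 arises from a prochiral methylene, and the phthalimido-tert-leucinate pocket around the rhodium carbene decides which of the two enantiotopic hydrogens is replaced, here the one leading to (2S). The step needs C–H insertion to win over oxonium ylide formation at O1 with [1,2]-benzyl shift, over cyclopropanation and over attack on a silyl ether oxygen. The substrate secures this because the C2–H bonds are doubly activated (alpha to O1 and benzylic to a 2,4-dioxygenated ring), O1 is a weakly nucleophilic aryl ether oxygen crowded by two ortho substituents, the prenyl group sits meta to the acyl carbon and cannot reach the carbene, and the TBS ethers carry no activated C–H bond.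

Step 10
Reactants: 14 (2S)-5,7-bis(TBSO)-2-[7-(TBSO)-2,2-dimethyl-2H-chromen-6-yl]-8-(3-methylbut-2-en-1-yl)chroman-4-one
Product: 15 (2S)-5,7-dihydroxy-2-(7-hydroxy-2,2-dimethyl-2H-chromen-6-yl)-8-(3-methylbut-2-en-1-yl)chroman-4-one
Conditions: HF·pyridine, excess pyridine, THF, 0 °C to rt
Reagents that add atoms: none
Why: Fluoride cleavage of the three aryl silyl ethers under buffered, weakly acidic conditions, which generate no phenoxide able to open ring C by retro-oxa-Michael reaction, so C2 should keep its configuration while the prenyl and chromene alkenes stay untouched.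

**Compound list**

1 | 2,4,6-trihydroxyacetophenone | CC(=O)c1c(O)cc(O)cc1O | starting material
2 | 1-bromo-3-methylbut-2-ene | CC(C)=CCBr | starting material
3 | 1-[2,4,6-trihydroxy-3-(3-methylbut-2-en-1-yl)phenyl]ethanone | CC(=O)c1c(O)cc(O)c(CC=C(C)C)c1O | intermediate
4 | 1-[4,6-bis(tert-butyldimethylsilyloxy)-2-hydroxy-3-(3-methylbut-2-en-1-yl)phenyl]ethanone | CC(=O)c1c(O[Si](C)(C)C(C)(C)C)cc(O[Si](C)(C)C(C)(C)C)c(CC=C(C)C)c1O | intermediate
5 | 7-hydroxy-2,2-dimethylchroman-4-one | CC1(C)CC(=O)c2ccc(O)cc2O1 | starting material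
6 | 2,2-dimethylchromane-4,7-diol (racemic, not isolated) | CC1(C)CC(O)c2ccc(O)cc2O1 | intermediate
7 | 2,2-dimethyl-2H-chromen-7-ol | CC1(C)C=Cc2ccc(O)cc2O1 | intermediate
8 | 7-hydroxy-2,2-dimethyl-2H-chromene-6-carbaldehyde | CC1(C)C=Cc2cc(C=O)c(O)cc2O1 | intermediate
9 | 7-(tert-butyldimethylsilyloxy)-2,2-dimethyl-2H-chromene-6-carbaldehyde | CC1(C)C=Cc2cc(C=O)c(O[Si](C)(C)C(C)(C)C)cc2O1 | intermediate
10 | [7-(tert-butyldimethylsilyloxy)-2,2-dimethyl-2H-chromen-6-yl]methanol | CC1(C)C=Cc2cc(CO)c(O[Si](C)(C)C(C)(C)C)cc2O1 | intermediate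
11 | 1-{2-{[7-(tert-butyldimethylsilyloxy)-2,2-dimethyl-2H-chromen-6-yl]methoxy}-4,6-bis(tert-butyldimethylsilyloxy)-3-(3-methylbut-2-en-1-yl)phenyl}ethanone | CC(=O)c1c(O[Si](C)(C)C(C)(C)C)cc(O[Si](C)(C)C(C)(C)C)c(CC=C(C)C)c1OCc1cc2c(cc1O[Si](C)(C)C(C)(C)C)OC(C)(C)C=C2 | intermediate
12 | 1-{2-{[7-(tert-butyldimethylsilyloxy)-2,2-dimethyl-2H-chromen-6-yl]methoxy}-4,6-bis(tert-butyldimethylsilyloxy)-3-(3-methylbut-2-en-1-yl)phenyl}-4,4,4-trifluorobutane-1,3-dione (not isolated) | O=C(CC(=O)C(F)(F)F)c1c(O[Si](C)(C)C(C)(C)C)cc(O[Si](C)(C)C(C)(C)C)c(CC=C(C)C)c1OCc1cc2c(cc1O[Si](C)(C)C(C)(C)C)OC(C)(C)C=C2 | intermediate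
13 | 1-{2-{[7-(tert-butyldimethylsilyloxy)-2,2-dimethyl-2H-chromen-6-yl]methoxy}-4,6-bis(tert-butyldimethylsilyloxy)-3-(3-methylbut-2-en-1-yl)phenyl}-2-diazoethanone | [N-]=[N+]=CC(=O)c1c(O[Si](C)(C)C(C)(C)C)cc(O[Si](C)(C)C(C)(C)C)c(CC=C(C)C)c1OCc1cc2c(cc1O[Si](C)(C)C(C)(C)C)OC(C)(C)C=C2 | intermediate
14 | (2S)-5,7-bis(tert-butyldimethylsilyloxy)-2-[7-(tert-butyldimethylsilyloxy)-2,2-dimethyl-2H-chromen-6-yl]-8-(3-methylbut-2-en-1-yl)chroman-4-one | CC(C)=CCc1c(O[Si](C)(C)C(C)(C)C)cc(O[Si](C)(C)C(C)(C)C)c2c1O[C@H](c1cc3c(cc1O[Si](C)(C)C(C)(C)C)OC(C)(C)C=C3)CC2=O | intermediate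
15 | (2S)-5,7-dihydroxy-2-(7-hydroxy-2,2-dimethyl-2H-chromen-6-yl)-8-(3-methylbut-2-en-1-yl)chroman-4-one | CC(C)=CCc1c(O)cc(O)c2c1O[C@H](c1cc3c(cc1O)OC(C)(C)C=C3)CC2=O | target

**Count and risks**

Total step count: 10. Longest linear sequence: 8 steps (5 to 15 through steps 3, 4, 5, 6, 7, 8, 9 and 10).

Steps most likely to fail:

1. Step 9. The carbenoid may add to O1 and form an oxonium ylide that undergoes a [1,2]-benzyl shift, or hydride transfer may run ahead of C–C bond formation and loosen the catalyst's control over the two enantiotopic hydrogens. Fallback: set out from 4 and 9. Aldol condensation (LiN(SiMe3)2, THF, −78 °C to rt, Claisen–Schmidt type) should give the chalcone (E)-1-[4,6-bis(TBSO)-2-hydroxy-3-(3-methylbut-2-en-1-yl)phenyl]-3-[7-(TBSO)-2,2-dimethyl-2H-chromen-6-yl]prop-2-en-1-one F1. Intramolecular oxa-Michael addition of its single free phenol (NaOAc, EtOH, reflux) closes ring C to the racemic tris-TBS flavanone F2. Preparative HPLC on an amylose tris(3,5-dimethylphenylcarbamate) chiral phase then separates the enantiomers, and the (2S) enantiomer is 14, where the route resumes.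

2. Step 2. The second silylation may fail to distinguish the two carbonyl-flanking hydroxyls, giving the regioisomer with the free hydroxyl away from the prenyl group. Fallback: set out from 1. Bis-silylation (TBSCl, imidazole) gives the symmetric 1-[2-hydroxy-4,6-bis(TBSO)phenyl]ethanone F3, in which the two ortho hydroxyls are equivalent and no regiochemical question arises. Tsuji–Trost O-allylation with tert-butyl 2-methylbut-3-en-2-yl carbonate and Pd(PPh3)4 (zerovalent palladium) in THF at 0 °C gives the reverse-prenyl ether 1-[2-(2-methylbut-3-en-2-yloxy)-4,6-bis(TBSO)phenyl]ethanone F4. Heating in toluene triggers the aromatic Claisen rearrangement to the only free ortho carbon, which places the prenyl group next to the liberated hydroxyl and gives 4.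

3. Step 7. Displacement by the hindered, hydrogen-bonded phenol may be slow, while the electron-rich benzylic oxyphosphonium ion ionises and is lost to C-alkylation or quinone methide formation. Fallback: set out from 10. Appel bromination (CBr4, PPh3, CH2Cl2, 0 °C) gives 6-(bromomethyl)-7-(TBSO)-2,2-dimethyl-2H-chromene F5. Williamson-type O-alkylation of 4 with F5 promoted by Ag2O in toluene at rt, under non-basic conditions that spare the silyl ethers, gives 11.

Further compounds
F1 | step 9 | (E)-1-[4,6-bis(tert-butyldimethylsilyloxy)-2-hydroxy-3-(3-methylbut-2-en-1-yl)phenyl]-3-[7-(tert-butyldimethylsilyloxy)-2,2-dimethyl-2H-chromen-6-yl]prop-2-en-1-one | CC(C)=CCc1c(O)c(C(=O)/C=C/c2cc3c(cc2O[Si](C)(C)C(C)(C)C)OC(C)(C)C=C3)c(O[Si](C)(C)C(C)(C)C)cc1O[Si](C)(C)C(C)(C)C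
F2 | step 9 | racemic 5,7-bis(tert-butyldimethylsilyloxy)-2-[7-(tert-butyldimethylsilyloxy)-2,2-dimethyl-2H-chromen-6-yl]-8-(3-methylbut-2-en-1-yl)chroman-4-one | CC(C)=CCc1c(O[Si](C)(C)C(C)(C)C)cc(O[Si](C)(C)C(C)(C)C)c2c1OC(c1cc3c(cc1O[Si](C)(C)C(C)(C)C)OC(C)(C)C=C3)CC2=O
F3 | step 2 | 1-[2-hydroxy-4,6-bis(tert-butyldimethylsilyloxy)phenyl]ethanone | CC(=O)c1c(O)cc(O[Si](C)(C)C(C)(C)C)cc1O[Si](C)(C)C(C)(C)C
F4 | step 2 | 1-[2-(2-methylbut-3-en-2-yloxy)-4,6-bis(tert-butyldimethylsilyloxy)phenyl]ethanone | CC(=O)c1c(OC(C)(C)C=C)cc(O[Si](C)(C)C(C)(C)C)cc1O[Si](C)(C)C(C)(C)C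
F5 | step 7 | 6-(bromomethyl)-7-(tert-butyldimethylsilyloxy)-2,2-dimethyl-2H-chromene | CC1(C)C=Cc2cc(CBr)c(O[Si](C)(C)C(C)(C)C)cc2O1
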